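## Retrosynthetic overview

1. **Feature.** In the nine-membered carbocycle, the run C7(CH3)–C6–C5–C4a–C11a–C11, with C4–C3 attached to C4a, is the p-menthane skeleton of (S)-limonene, whose stereocentre becomes C4a. Only C8–C9–C10 are missing between C7 and C11.
2. **Endgame.** Target ⇒ Z-C7=C8 tricycle 29, by desilylation, hydroxyl-directed epoxidation of Z-C8=C9, E→Z equilibration, selenide/selenoxide transposition and Shi epoxidation. Tricycle 29 ⇒ pyran methyl acetal 16 plus allylic alcohol 26 (C12–C15, from 2,3-O-isopropylidene-D-erythronolactone), by C4=C12 ring-closing metathesis and C3–O acetal exchange.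
3. **Key disconnection.** 16 ⇒ cyclononenone 15 (C11 methylenation) ⇒ 2-methylene-7-methyl-7-vinyloxepane 14 (Claisen ring expansion makes C9–C10 and breaks C7–O) ⇒ lactone 13 (lactone methylenation).
4. **Start.** 13 ⇒ limonene, by ring-olefin cleavage, vinyl addition, lactonisation, C1 hydroxymethylation and C3 allylic oxidation. The C3 oxidation is done at the lactone stage, where the isopropenyl group is the only olefin that has allylic hydrogens.
5. **Ring order.** Oxepanone → pyran → nine-membered carbocycle (oxepane consumed) → dihydrofuran → oxirane.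

Key step: step 9

**Numbering used throughout.** C1 = pyran OCH2; C3 = acetal CH; C4/C12 = dihydrofuran olefin; C13 = dihydrofuran OCH; C14/C15 = side-chain carbinols; C4a/C11a = ring-fusion CH; C5, C6, C10 = ring CH2; C7 = methyl carbinol; C8/C9 = oxirane; C11 = carbon bearing methylene C19.

**Remark.** The vinyl addition of step 3 is not expected to be selective at C7, so 6–14 are carried as unseparated C7 epimer pairs. Names and SMILES show the 7S epimer. Both converge in step 9, where C7 becomes sp2.

## Route

Step 1
Reactants: 1 (S)-(−)-limonene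
Product: 3 (3S)-3-isopropenyl-6-oxoheptanal, via ozonide 2 (not isolated)
Conditions: O3 (1.0 equiv, Sudan Red 7B end point), CH2Cl2, −78 °C; then Me2S, −78 °C → rt
Reagents that add atoms: ozone, [O-][O+]=O
Why: Ozonolysis with reductive work-up; the trisubstituted ring olefin is the more electron-rich one and is consumed first when ozone is titrated, which opens the ring between the future C7 (methyl ketone) and C11 (aldehyde) and leaves the stereocentre (future C4a) untouched.

Step 2
Reactants: 3 (3S)-3-isopropenyl-6-oxoheptanal
Product: 4 (3S)-3-isopropenyl-6-oxoheptanoic acid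
Conditions: NaClO2, NaH2PO4, 2-methyl-2-butene, tBuOH–H2O, 0 °C → rt
Reagents that add atoms: sodium chlorite, [Na+].[O-]Cl=O
Why: Pinnick oxidation takes only the aldehyde to the acid, and the scavenger olefin removes HOCl before it can attack the isopropenyl group.

Step 3
Reactants: 4 (3S)-3-isopropenyl-6-oxoheptanoic acid; 5 vinylmagnesium bromide
Product: 6 (3S,6S)-6-hydroxy-6-methyl-3-isopropenyloct-7-enoic acid
Conditions: 5 (3.2 equiv), THF, −78 → 0 °C; aq. citric acid
Reagents that add atoms: vinylmagnesium bromide (5), C=C[Mg]Br
Why: Grignard 1,2-addition to the methyl ketone while the acid is masked as its magnesium carboxylate; C7 forms without useful control from the remote C4a centre, which is harmless because C7 is erased in step 9.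

Step 4
Reactants: 6 (3S,6S)-6-hydroxy-6-methyl-3-isopropenyloct-7-enoic acid
Product: 8 (4S,7S)-7-methyl-4-isopropenyl-7-vinyloxepan-2-one, via mixed anhydride 7 (not isolated)
Conditions: 2,4,6-Cl3C6H2COCl, Et3N, THF, rt; then slow addition to DMAP, toluene (2 mM), 80–110 °C
Reagents that add atoms: none
Why: Yamaguchi lactonisation under high dilution closes the seven-membered ring O–C7–C6–C5–C4a–C11a–C11; the acyl-pyridinium is reactive enough for the tertiary alcohol and the geminal substitution at C7 favours closure, with the C7–O bond kept intact.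

Step 5
Reactants: 8 (4S,7S)-7-methyl-4-isopropenyl-7-vinyloxepan-2-one
Product: 10 (3S,4S,7S)-3-(hydroxymethyl)-7-methyl-4-isopropenyl-7-vinyloxepan-2-one, via lithium enolate 9 (not isolated)
Conditions: iPr2NLi, THF, −78 °C; CH2O (g), −78 °C; AcOH quench at −78 °C
Reagents that add atoms: formaldehyde, C=O
Why: Aldol hydroxymethylation of the lactone enolate; formaldehyde approaches anti to the neighbouring C4a isopropenyl group and so sets C11a trans to C4a, and the low temperature keeps the allylic ester enolate from its own [3,3] shift.

Step 6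
Reactants: 10 (3S,4S,7S)-3-(hydroxymethyl)-7-methyl-4-isopropenyl-7-vinyloxepan-2-one
Product: 12 C3 lactol (pyran closed between the C1 oxygen and C3; trans-fused to the oxepanone), via enal 11 (not isolated)
Conditions: SeO2 (1.1 equiv), 1,4-dioxane, 70 °C
Reagents that add atoms: selenium dioxide, O=[Se]=O
Why: Riley allylic oxidation (ene reaction, then [2,3] shift) takes the isopropenyl CH3 to the C3 aldehyde; this is the only olefin with allylic hydrogens because the vinyl group sits on quaternary C7, tertiary allylic esters tolerate the reagent, and the C1 hydroxyl traps the enal as the six-membered lactol whose anomeric centre equilibrates.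

Step 7
Reactants: 12 C3 lactol
Product: 13 methyl acetal (axial OMe at C3; 3-methylenetetrahydropyran trans-fused to the oxepan-2-one)
Conditions: MeOH (10 equiv), pyridinium p-toluenesulfonate (PPTS, cat.), 4 Å MS, CH2Cl2, rt
Reagents that add atoms: methanol, CO
Why: Acid-catalysed acetalisation through the allyl-stabilised oxocarbenium ion; the anomeric effect and the avoidance of A(1,3) strain with the C4 methylene both place OMe axial, and PPTS is too weak to open the lactone.

Step 8
Reactants: 13 methyl acetal lactone
Product: 14 2-methylene-7-methyl-7-vinyloxepane, trans-fused at C4a/C11a to the 2-methoxy-3-methylenetetrahydropyran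
Conditions: Cp2TiMe2 (2.5 equiv), toluene, 70 °C, dark; filtration through basic Al2O3
Reagents that add atoms: dimethyltitanocene, C[Ti](C)(C1C=CC=C1)C1C=CC=C1
Why: Petasis methylenation (Cp2Ti=CH2, oxatitanacyclobutane, cycloreversion) converts the lactone C11=O into the exocyclic enol ether C11=C10 under non-acidic, non-basic conditions that spare the acetal, the olefins and C11a.

Step 9
Reactants: 14 2-methylene-7-methyl-7-vinyloxepane (pyran-fused)
Product: 15 (Z)-cyclonon-4-enone (C11 ketone; Z-C7=C8 bearing the C7 methyl; trans-fused at C4a/C11a to the methoxy-methylene-pyran)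
Conditions: o-xylene (0.01 M), Et3N (trace), BHT, base-washed sealed tube, 140–160 °C
Reagents that add atoms: none
Why: Heating lets the allyl vinyl ether C10=C11–O–C7–C8=C9 undergo a concerted suprafacial [3,3] shift (aliphatic Claisen rearrangement) that forms C9–C10, breaks C7–O and turns C11 into a ketone, the C=O bond gained paying for the medium-ring strain. The closest known reaction type is the lactone-methylenation/Claisen ring expansion of 2-methylene-6-vinyltetrahydropyrans to 4-cyclooctenones, together with its ketene-acetal variant that turns seven-membered vinyl dioxepanes into nine-membered lactones. The nine-membered carbocycle is closed by ring enlargement: the six oxepane carbons are kept and C10, C9 and C8 are spliced in through a bridged chair-like six-centre array with the vinyl group axial on the oxepane. No stereocentre is created, C7 is erased so both C7 epimers converge, C4a and C11a are spectators, and the only new stereo-element, the C7=C8 geometry, is fixed as Z because the tether C6–C5–C4a–C11a can span the array only with C6 axial on the chair, that is cis to C9, while a boat array would need ring torsions a seven-membered ring cannot reach. The 7S epimer reaches this array with both ring-fusion bonds equatorial, whereas the 7R epimer must pass through a twist form and should need the longer heating. The selectivity needed is Claisen over a Cope shift of C10=C11–C11a–C4a–C4=CH2 and over acid-induced migration of the enol ether double bond: the trans-fused pyran holds C11 and C4 antiperiplanar about C4a–C11a, which excludes the Cope array, and the basic medium suppresses the migration.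

Step 10
Reactants: 15 (Z)-cyclonon-4-enone
Product: 16 C11 exocyclic methylene (C19) compound
Conditions: Cp2TiMe2 (2 equiv), toluene, 75 °C, dark
Reagents that add atoms: dimethyltitanocene, C[Ti](C)(C1C=CC=C1)C1C=CC=C1
Why: Petasis methylenation of the hindered, enolisable ketone; the reagent is not basic, so the adjacent C11a centre is not epimerised.

Step 11
Reactants: 17 2,3-O-isopropylidene-D-erythronolactone
Product: 18 2-[(4R,5R)-5-(hydroxymethyl)-2,2-dimethyl-1,3-dioxolan-4-yl]propan-2-ol
Conditions: MeMgBr (3 equiv), THF, 0 °C → rt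
Reagents that add atoms: methylmagnesium bromide, C[Mg]Br
Why: Double Grignard addition turns the lactone carbonyl into the C15 dimethyl carbinol and frees the primary C12 hydroxyl; C13 and C14 come unchanged from the chiral pool.

Step 12
Reactants: 18 diol
Product: 21 furanose lactol (C12 hemiacetal closed by the C15 oxygen), via alkoxysulfonium chloride 19 (not isolated), via hydroxy aldehyde 20 (not isolated)
Conditions: (COCl)2 (1.1 equiv), DMSO, CH2Cl2, −78 °C; Et3N, −78 °C → rt
Reagents that add atoms: none
Why: Swern oxidation touches only the primary alcohol, and the aldehyde is released, and closes to the lactol, only after the activated sulfoxide is spent, so no lactone forms.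

Step 13
Reactants: 21 furanose lactol
Product: 22 2-[(4R,5R)-2,2-dimethyl-5-vinyl-1,3-dioxolan-4-yl]propan-2-ol
Conditions: Ph3PCH3Br, KOtBu (3 equiv of ylide), THF, 0 °C → rt
Reagents that add atoms: methyltriphenylphosphonium bromide, C[P+](c1ccccc1)(c1ccccc1)c1ccccc1.[Br-]
Why: Wittig methylenation of the lactol through its open aldehyde form; the low standing concentration of aldehyde protects the α-alkoxy centre C13 from epimerisation.

Step 14
Reactants: 22 vinyl dioxolane
Product: 23 (3R,4R)-2-methylhex-5-ene-2,3,4-triol
Conditions: AcOH–H2O (4:1), 40 °C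
Reagents that add atoms: none
Why: Mild acid hydrolysis of the isopropylidene acetal, needed because it bridges O13 and O14 whereas O13 must be free for the coupling.

Step 15
Reactants: 23 triol
Product: 24 (3R,4R)-4,5-dihydroxy-5-methylhex-1-en-3-yl pivalate
Conditions: tBuCOCl (1.05 equiv), pyridine, CH2Cl2, −20 → 0 °C
Reagents that add atoms: pivaloyl chloride, CC(C)(C)C(=O)Cl
Why: Sterically selective acylation; the allylic C13 hydroxyl is the least hindered, C14–OH lies next to the fully substituted C15, and C15–OH is tertiary.

Step 16
Reactants: 24 pivalate diol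
Product: 25 (3R,4R)-5-methyl-4,5-bis(triethylsilyloxy)hex-1-en-3-yl pivalate
Conditions: Et3SiOTf (2.5 equiv), 2,6-lutidine, CH2Cl2, −78 → 0 °C
Reagents that add atoms: triethylsilyl trifluoromethanesulfonate, CC[Si](CC)(CC)OS(=O)(=O)C(F)(F)F
Why: Silyl triflate silylation covers the hindered secondary and the tertiary hydroxyl with groups that fluoride removes at the end without acid or strong base; the cold, non-nucleophilic medium prevents acyl migration.

Step 17
Reactants: 25 bis-silyl pivalate
Product: 26 (3R,4R)-5-methyl-4,5-bis(triethylsilyloxy)hex-1-en-3-ol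
Conditions: iBu2AlH (2.2 equiv), CH2Cl2, −78 °C
Reagents that add atoms: none
Why: Reductive cleavage of the pivalate frees only O13; the aluminium alkoxide formed does not promote silyl migration.

Step 18
Reactants: 16 C11 methylene methyl acetal; 26 allylic alcohol
Product: 27 mixed acetal (O13 axial at C3 in place of OMe)
Conditions: 26 (1.3 equiv), PPTS (0.15 equiv), 5 Å MS, benzene, 60 °C
Reagents that add atoms: none
Why: Acid-catalysed transacetalisation through the allyl-stabilised cyclic oxocarbenium ion, driven by sieve uptake of methanol; attack occurs at C3 and the anomeric effect with A(1,3) strain should favour the axial C3 anomer, which is corrected in step 20.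

Step 19
Reactants: 27 mixed acetal
Product: 28 3-epi tricycle (2,5-dihydrofuran closed; C4=C12)
Conditions: (H2IMes)(PCy3)Cl2Ru=CHPh (second-generation Grubbs catalyst, 5–10 mol %), toluene (2 mM), 60–80 °C
Reagents that add atoms: none
Why: Ring-closing metathesis starts at the monosubstituted C12 vinyl group and closes the five-membered ring onto the C4 methylene with loss of ethene; the trisubstituted C7=C8 and the hindered C11=C19 olefins are poor partners, and C13 keeps its configuration.

Step 20
Reactants: 28 3-epi tricycle
Product: 29 tricycle with the natural C3 configuration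
Conditions: PPTS (0.2 equiv), CH2Cl2, 40 °C
Reagents that add atoms: none
Why: Acid-catalysed acetal epimerisation under thermodynamic control; both oxygens stay tethered, so ionisation and re-closure only invert C3, and the epimer with the dihydrofuran oxygen equatorial (coplanar with C4=C12) lets the trans-fused pyran sit as a chair instead of a twist-boat.

Step 21
Reactants: 29 tricycle
Product: 30 (7S,8R)-7,8-epoxide
Conditions: D-fructose-derived Shi ketone (0.3 equiv), Oxone (2KHSO5·KHSO4·K2SO4), K2CO3, Bu4NHSO4, Na2B4O7/Na2(EDTA) buffer (pH 10.5), MeCN–CH2(OMe)2–H2O, 0 °C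
Reagents that add atoms: potassium peroxymonosulfate, [K+].[O-]S(=O)(=O)OO
Why: Shi epoxidation; the chiral dioxirane selects the only trialkyl-substituted, electron-rich olefin, and its spiro transition state, in the sense known for 1-substituted cycloalkenes, delivers oxygen to the ring face that carries C1 at C11a, which sets C7 (and C8 provisionally) by reagent control.

Step 22
Reactants: 30 (7S,8R)-7,8-epoxide
Product: 33 (E)-C8=C9 allylic alcohol (7S tertiary carbinol), via hydroxy selenide 31 (not isolated), via selenoxide 32 (not isolated)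
Conditions: PhSeSePh, NaBH4, EtOH, reflux; then 30% H2O2, pyridine, THF, 0 °C → rt
Reagents that add atoms: none
Why: Epoxide-to-allylic-alcohol transposition (selenolate opening, selenoxide syn elimination); the soft nucleophile attacks secondary C8 with inversion so the C7–O bond and configuration are kept, the selenoxide can eliminate only towards C9 because C7 is quaternary, and since the planar five-centre transition state in a nine-membered ring is reached most easily at a ring torsion near 120°, the E-olefin is expected, any Z isomer formed being 34 already.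

Step 23
Reactants: 33 (E)-allylic alcohol
Product: 34 (Z)-C8=C9 allylic alcohol
Conditions: PhSSPh (0.2 equiv), hν (350 nm), benzene, rt
Reagents that add atoms: none
Why: Thiyl-radical addition–elimination equilibrates the disubstituted ring olefin towards the less strained Z-cyclononene, the operation that turns the E ring olefin of caryophyllene into isocaryophyllene without touching its exocyclic methylene; no stereocentre is affected.

Step 24
Reactants: 34 (Z)-allylic alcohol
Product: 35 bis(triethylsilyl) ether of the target (cis-8,9-epoxide syn to the C7 hydroxyl)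
Conditions: VO(acac)2 (5 mol %), tBuOOH (decane), CH2Cl2, 0 °C
Reagents that add atoms: tert-butyl hydroperoxide, CC(C)(C)OO
Why: Vanadium-catalysed hydroxyl-directed epoxidation; the C7 vanadate delivers oxygen to the face of Z-C8=C9 syn to the hydroxyl, the sense established for Z-cyclooct-2-enol and Z-cyclonon-2-enol (cis epoxy alcohols), which sets C8 and C9 and leaves the undirected olefins alone.

Step 25
Reactants: 35 bis(triethylsilyl) ether
Product: 36 CNP0281409.2 (target)
Conditions: Bu4NF, AcOH (1:1), THF, 0 °C → rt
Reagents that add atoms: none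
Why: Buffered fluoride desilylation frees C14–OH and C15–OH without acid (acetal, oxirane) or free alkoxide (epoxide migration), and the syn arrangement of C7–O and the oxirane also disfavours backside attack at C8.

## Compound list

1 | (S)-(−)-limonene | CC1=CC[C@@H](C(C)=C)CC1 | starting material
2 | secondary ozonide of the ring olefin of 1 (acetal carbons undefined) | CC12CC[C@H](C(C)=C)CC(OO1)O2 | intermediate
3 | (3S)-3-isopropenyl-6-oxoheptanal | O=CC[C@H](CCC(C)=O)C(C)=C | intermediate
4 | (3S)-3-isopropenyl-6-oxoheptanoic acid | OC(=O)C[C@H](CCC(C)=O)C(C)=C | intermediate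
5 | vinylmagnesium bromide | C=C[Mg]Br | starting material
6 | (3S,6S)-6-hydroxy-6-methyl-3-isopropenyloct-7-enoic acid (6R epimer carried along) | OC(=O)C[C@H](CC[C@](C)(O)C=C)C(C)=C | intermediate
7 | mixed 2,4,6-trichlorobenzoic anhydride of 6 | O=C(OC(=O)c1c(Cl)cc(Cl)cc1Cl)C[C@H](CC[C@](C)(O)C=C)C(C)=C | intermediate
8 | (4S,7S)-7-methyl-4-isopropenyl-7-vinyloxepan-2-one | O=C1O[C@](C)(C=C)CC[C@H](C(C)=C)C1 | intermediate
9 | lithium enolate of 8 | [Li]OC1=C[C@@H](C(C)=C)CC[C@@](C)(C=C)O1 | intermediate
10 | (3S,4S,7S)-3-(hydroxymethyl)-7-methyl-4-isopropenyl-7-vinyloxepan-2-one | O=C1O[C@](C)(C=C)CC[C@H](C(C)=C)[C@H]1CO | intermediate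
11 | C3 enal of 10 (2-substituted acrolein on C4a) | O=C1O[C@](C)(C=C)CC[C@H](C(=C)C=O)[C@H]1CO | intermediate
12 | C3 lactol, pyran trans-fused to the oxepanone (axial anomer drawn) | O=C1O[C@](C)(C=C)CC[C@@H]2C(=C)[C@@H](O)OC[C@@H]12 | intermediate
13 | methyl acetal of 12 (axial OMe) | O=C1O[C@](C)(C=C)CC[C@@H]2C(=C)[C@@H](OC)OC[C@@H]12 | intermediate
14 | 2-methylene-7-methyl-7-vinyloxepane fused to the methoxy-methylene-pyran (Claisen precursor) | C=C1O[C@](C)(C=C)CC[C@@H]2C(=C)[C@@H](OC)OC[C@@H]12 | intermediate
15 | (Z)-cyclonon-4-enone fused to the methoxy-methylene-pyran (Claisen product) | O=C1CC/C=C(C)\CC[C@@H]2C(=C)[C@@H](OC)OC[C@@H]12 | intermediate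
16 | C11 methylene analogue of 15 | C=C1CC/C=C(C)\CC[C@@H]2C(=C)[C@@H](OC)OC[C@@H]12 | intermediate
17 | 2,3-O-isopropylidene-D-erythronolactone | O=C1OC[C@H]2OC(C)(C)O[C@@H]12 | starting material
18 | 2-[(4R,5R)-5-(hydroxymethyl)-2,2-dimethyl-1,3-dioxolan-4-yl]propan-2-ol | OC[C@H]1OC(C)(C)O[C@H]1C(C)(C)O | intermediate
19 | dimethyl(alkoxy)sulfonium chloride of 18 (at O12) | C[S+](C)OC[C@H]1OC(C)(C)O[C@H]1C(C)(C)O.[Cl-] | intermediate
20 | hydroxy aldehyde (C12 aldehyde) | O=C[C@H]1OC(C)(C)O[C@H]1C(C)(C)O | intermediate
21 | furanose lactol of 20 (anomeric mixture) | OC1OC(C)(C)[C@@H]2OC(C)(C)O[C@H]12 | intermediate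
22 | 2-[(4R,5R)-2,2-dimethyl-5-vinyl-1,3-dioxolan-4-yl]propan-2-ol | C=C[C@H]1OC(C)(C)O[C@H]1C(C)(C)O | intermediate
23 | (3R,4R)-2-methylhex-5-ene-2,3,4-triol | C=C[C@@H](O)[C@@H](O)C(C)(C)O | intermediate
24 | (3R,4R)-4,5-dihydroxy-5-methylhex-1-en-3-yl pivalate | C=C[C@@H](OC(=O)C(C)(C)C)[C@@H](O)C(C)(C)O | intermediate
25 | (3R,4R)-5-methyl-4,5-bis(triethylsilyloxy)hex-1-en-3-yl pivalate | C=C[C@@H](OC(=O)C(C)(C)C)[C@@H](O[Si](CC)(CC)CC)C(C)(C)O[Si](CC)(CC)CC | intermediate
26 | (3R,4R)-5-methyl-4,5-bis(triethylsilyloxy)hex-1-en-3-ol | C=C[C@@H](O)[C@@H](O[Si](CC)(CC)CC)C(C)(C)O[Si](CC)(CC)CC | intermediate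
27 | mixed C3 acetal of 16 and 26 (axial anomer) | C=C1CC/C=C(C)\CC[C@@H]2C(=C)[C@@H](O[C@H](C=C)[C@@H](O[Si](CC)(CC)CC)C(C)(C)O[Si](CC)(CC)CC)OC[C@@H]12 | intermediate
28 | 3-epi tricycle | C=C1CC/C=C(C)\CC[C@@H]2C3=C[C@H]([C@@H](O[Si](CC)(CC)CC)C(C)(C)O[Si](CC)(CC)CC)O[C@H]3OC[C@@H]12 | intermediate
29 | tricycle with natural C3, Z-C7=C8 | C=C1CC/C=C(C)\CC[C@@H]2C3=C[C@H]([C@@H](O[Si](CC)(CC)CC)C(C)(C)O[Si](CC)(CC)CC)O[C@@H]3OC[C@@H]12 | intermediate
30 | (7S,8R)-7,8-epoxide | C=C1CC[C@H]2O[C@@]2(C)CC[C@@H]3C4=C[C@H]([C@@H](O[Si](CC)(CC)CC)C(C)(C)O[Si](CC)(CC)CC)O[C@@H]4OC[C@@H]13 | intermediate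
31 | 7-hydroxy-8-phenylselenide (anti) | C=C1CC[C@H]([Se]c2ccccc2)[C@@](C)(O)CC[C@@H]2C3=C[C@H]([C@@H](O[Si](CC)(CC)CC)C(C)(C)O[Si](CC)(CC)CC)O[C@@H]3OC[C@@H]12 | intermediate
32 | selenoxide of 31 | C=C1CC[C@H]([Se](=O)c2ccccc2)[C@@](C)(O)CC[C@@H]2C3=C[C@H]([C@@H](O[Si](CC)(CC)CC)C(C)(C)O[Si](CC)(CC)CC)O[C@@H]3OC[C@@H]12 | intermediate
33 | (E)-C8=C9 allylic alcohol | C=C1C/C=C/[C@@](C)(O)CC[C@@H]2C3=C[C@H]([C@@H](O[Si](CC)(CC)CC)C(C)(C)O[Si](CC)(CC)CC)O[C@@H]3OC[C@@H]12 | intermediate
34 | (Z)-C8=C9 allylic alcohol | C=C1C/C=C\[C@@](C)(O)CC[C@@H]2C3=C[C@H]([C@@H](O[Si](CC)(CC)CC)C(C)(C)O[Si](CC)(CC)CC)O[C@@H]3OC[C@@H]12 | intermediate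
35 | 14,15-bis(triethylsilyl) ether of the target | C=C1C[C@H]2O[C@H]2[C@@](C)(O)CC[C@@H]2C3=C[C@H]([C@@H](O[Si](CC)(CC)CC)C(C)(C)O[Si](CC)(CC)CC)O[C@@H]3OC[C@@H]12 | intermediate
36 | CNP0281409.2 | C=C1C[C@H]2O[C@H]2[C@@](C)(O)CC[C@@H]2C3=C[C@H]([C@@H](O)C(C)(C)O)O[C@@H]3OC[C@@H]12 | target

## Step count and risks

Total step count: 25.
Longest linear sequence: 18 steps (steps 1–10 and 18–25, from (S)-limonene).

**Steps most likely to fail**

1. **Step 9 (key step).** Traces of acid may move the exocyclic enol ether double bond into the ring or hydrolyse it. The 7R epimer may also rearrange so slowly that thermal decomposition competes.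
   The fallback sets out from 14 and promotes the same [3,3] shift with a Lewis acid instead of heat (iBu3Al, CH2Cl2, −78 → 0 °C, kept cold to spare the acetal). Coordination to the ring oxygen weakens C7–O, and the aluminium reagent reduces the ketone as it forms, giving the cyclononenol F1, whose C11 configuration is of no consequence. Oxidation with Dess–Martin periodinane/NaHCO3 then returns the route to 15.

2. **Step 23.** The equilibrium may not lie far enough on the Z side because the quaternary C7 presses against C10 in the Z-olefin. Thiyl radicals may also add irreversibly to the 1,1-disubstituted olefins.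
   The fallback is stereospecific instead of thermodynamic and sets out from 33. VO(acac)2/tBuOOH gives the trans-epoxy alcohol F3; either trans diastereomer serves. LiPPh2 (THF) opens it at C9 with inversion, and MeI gives the hydroxyphosphonium iodide F4. The betaine of F4 collapses by syn elimination of the phosphine oxide, which inverts the olefin geometry and returns the route to 34. Any 34 already present after step 22 is separated first and used directly.

3. **Step 21.** The facial preference of the chiral dioxirane may be overridden by peripheral attack on the exposed face of the ring olefin, giving poor or reversed facial selectivity at C7.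
   The fallback sets out from 29 and uses that same bias. NBS in aqueous THF (0 °C) forms the bromonium ion on the exposed face, and water opens it anti at tertiary C7, giving the bromohydrin F2 with the required C7 oxygen. K2CO3/MeOH then closes F2 by displacement of bromide at C8 to the oxirane on the hindered face, returning the route to 30.

Further compounds
F1 | step 9 | C11 carbinol of 15 (cyclononenol) | O[C@H]1CC/C=C(C)\CC[C@@H]2C(=C)[C@@H](OC)OC[C@@H]12
F2 | step 21 | 8-bromo-7-hydroxy compound (bromohydrin, anti) | C=C1CC[C@H](Br)[C@@](C)(O)CC[C@@H]2C3=C[C@H]([C@@H](O[Si](CC)(CC)CC)C(C)(C)O[Si](CC)(CC)CC)O[C@@H]3OC[C@@H]12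
F3 | step 23 | trans-8,9-epoxy-7-ol | C=C1C[C@@H]2O[C@H]2[C@@](C)(O)CC[C@@H]2C3=C[C@H]([C@@H](O[Si](CC)(CC)CC)C(C)(C)O[Si](CC)(CC)CC)O[C@@H]3OC[C@@H]12
F4 | step 23 | 7,8-dihydroxy-9-(methyldiphenylphosphonio) iodide | C=C1C[C@@H]([P+](C)(c2ccccc2)c2ccccc2)[C@@H](O)[C@@](C)(O)CC[C@@H]2C3=C[C@H]([C@@H](O[Si](CC)(CC)CC)C(C)(C)O[Si](CC)(CC)CC)O[C@@H]3OC[C@@H]12.[I-]
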